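(All constants were drawn at random within sensible limits.)

Late in a run I stop asking where the material could go and ask how many lifetimes of the step from loose adduct to target the flask has been given.

in all of them: starting material 0.020 M; reagent 0.0200 M; capture agent 6.00 mM; time 20 s

| run | temperature | remark |
|---|---|---|
| oak | −10 °C |  |
| ash | 20 °C |  |
| alder | −40 °C |  |
| cedar |  | at 20 °C until 15 s, from then on at −40 °C |

- the best flask by amount of target, in percent of the starting material charged; "all alike" if 1.5 percentage points covers them all (oak / ash / alder / cedar / all alike)
- amount of target at the end, in percent of the starting material charged, oak
- amount of target at the end, in percent of the starting material charged, ash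
- amount of target at the end, in percent of the starting material charged, alder
- amount of target at the end, in percent of the starting material charged, cedar

- target is meant together with its idle adduct
- the list of constants is for 20 °C, to be carried to other temperatures by the activation energies and enthalpies

    starting material + reagent ⇌ loose adduct (K1 = 113 /M, k1 = 5.59 /M/s, Ea1 = 37.0 kJ/mol, ΔH1 = −10.0 kJ/mol)
    loose adduct → target (k2 = 0.0584 /s, Ea2 = 87.0 kJ/mol)
    capture agent + loose adduct → trapped intermediate (k3 = 2.85 /M/s, Ea3 = 57.0 kJ/mol)
    reagent + target ⇌ idle adduct, settled at all times (K4 = 170 /M, ΔH4 = −51.0 kJ/mol)
    (constants at 20 °C)

**First.** Target forms at the rate constant of that step times c(loose adduct). The idle adduct is counted with target, so the sum grows at that rate however the two divide. Target in percent of the charge is therefore a count of turnovers times the mean share of loose adduct. At 20 °C the lifetime is 17.1 s, and against 20 s this gives 1.17. This is the turnover count, run time at temperature divided by lifetime.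

**Second.** The mean share brings in a second time, that of supply to loose adduct. Supply takes about 8.94 s at the start, shorter than the lifetime. From coldest to hottest, supply speeds up by 50, far less than the 9800 of the target step. Capture, pseudo-first-order at 0.0171 /s, runs at 0.293 of the target step's rate constant, so it trims target.

**Third.** Ash has the count above. Alder has 1.20 × 10⁻⁴. Cedar has 0.876 while warm and 2.99 × 10⁻⁵ while cold. Ash therefore leads these, and oak, colder than ash, has a smaller count, which I leave unreckoned. If the mean shares are alike, cedar ends at 0.749 of ash.

**Fourth.** The forecast names ash, with oak 0.29 %, ash 27 %, alder <0.001 % and cedar 20.5 %, on the ground that “cooling almost stops target formation”.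

**Fifth.** The simulation gives ash as best, with oak 0.300 %, ash 27.1 %, alder 0 % and cedar 20.6 %.

In cedar, the step to target ran during the warm stretch, with half its turnover done by 8.36 s while loose adduct stood near 24.2 % at the change. After the change, target with its idle adduct stayed at 20.6 %, while the idle adduct rose from 11.6 % to 20.5 %. Dividing by the counts gives a mean loose-adduct share of 23.2 % in ash and 23.5 % in cedar's warm stretch. The neighbour like cedar but charged with 0.080 M of reagent has the same warm count, and its 43.4 % of target gives a mean share of 49.5 %.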